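You are asked how much product this flask holds at 80 min, how far the left hand leads in it, and whether the exchange of hands keeps up.

- left-handed product and right-handed product together, in percent of the left-handed substrate and right-handed substrate charged together, at 80 min
- excess of left-handed product over right-handed product in the product at 80 min
- whether the exchange between left-handed substrate and right-handed substrate keeps pace with the reaction: how far the product's excess at 80 min gets from its value without exchange to its value with instant exchange (above 80 % keeps pace, below 20 % hardly takes part, else lags behind)

| setting | theta | beta | epsilon | flask |
|---|---|---|---|---|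
| left-handed substrate | 0.19 M | 0.42 M | 0.28 M | 0.28 M |
| right-handed substrate | 0.19 M | 0.42 M | 0.28 M | 0.28 M |
| coupling partner | 0.70 M | 0.70 M | 0.70 M | 0.700 M |
| racemization catalyst | 0.56 mM | 0.56 mM | 0.56 mM | 0.56 mM |
| added ligand | 0.34 mM | 0.34 mM | 0.34 mM | 0.34 mM |
| impurity | 0.83 mM | 0.83 mM | 1.7 mM | 0.83 mM |
| remark | run made earlier | run made earlier | run made earlier |  |
| time |  |  |  | 80 min |

- theta (time / min: left-handed product / %, right-handed product / %): 8.00: 7, 4; 12.0: 9, 2; 20.0: 16, 6; 25.0: 16, 6; 40.0: 27, 12; 60.0: 33, 19; 90.0: 40, 22
- beta (time / min: left-handed product / %, right-handed product / %): 8.00: 6, 3; 12.0: 12, 5; 20.0: 15, 5; 25.0: 18, 11; 40.0: 26, 12; 60.0: 31, 12; 90.0: 38, 16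
- epsilon (time / min: left-handed product / %, right-handed product / %): 8.00: 5, 6; 25.0: 18, 11; 40.0: 26, 12; 60.0: 30, 16; 90.0: 37, 19

(each reading ± 2 percentage points)

- coupling partner is single-handed; left-handed substrate and right-handed substrate are mirror images of each other, charged as a racemate, each of them at the stated concentration
- steps thought possible: racemization catalyst + added ligand <-> idle complex; coupling partner + right-handed substrate -> right-handed product; racemization catalyst + impurity -> spent catalyst; left-handed substrate + racemization catalyst <-> right-handed substrate + racemization catalyst; coupling partner + left-handed substrate -> left-handed product
- an excess is the difference of the two amounts in percent of their sum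
- an excess is below zero if the other one leads
- the handed part of coupling partner does not stay in what it makes, so the products of the two hands are mirror images too

Follow one molecule of substrate. If the hands do not flip, both wait for the same coupling partner, so the partner cancels when you compare their chances of surviving. Pooling the three runs at 40.0 min, 60.0 min and 90.0 min, I read 2.83. This is the fork number, the log of the surviving fraction of left-handed substrate over the same log for right-handed substrate, usually called the selectivity factor. It says the left hand goes faster.

My own reckoning scales the pooled right-handed product to 80 min, which leaves a fraction 65.4 % of the right-handed substrate. Raising that to the fork number leaves 30.1 % of the left-handed substrate. So without flips I expect 52.2 % product in this flask with excess 33.8 %, while instant exchange would hold the excess at 47.8 %.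

The fork number does not say which of these holds. A second number bears on that, impurity per catalyst, 1.48 in this flask, where the impurity outnumbers the catalyst. So I expect the exchange in this flask to stop early.

The forecast says 54 % and 33 %, and that the exchange hardly takes part: “The impurity exceeds the catalyst and probably kills it early”.

The flask gives 54.6 % and 29.4 %, and the exchange hardly takes part, getting 2.5 % of the way.

    racemization catalyst + added ligand ⇌ idle complex (K = 1200 M⁻¹, k = 330 M⁻¹ min⁻¹)
    coupling partner + right-handed substrate → right-handed product (k = 0.0120 M⁻¹ min⁻¹)
    racemization catalyst + impurity → spent catalyst (k = 4000 M⁻¹ min⁻¹)
    left-handed substrate + racemization catalyst ⇌ right-handed substrate + racemization catalyst, rate k4*[racemization catalyst]*[left-handed substrate] forward; the back reaction follows from the equilibrium constant (k = 910 M⁻¹ min⁻¹)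
    coupling partner + left-handed substrate → left-handed product (k = 0.0300 M⁻¹ min⁻¹)

In the flask, spent catalyst stands at >99.9 % of the catalyst charged by 40.0 min. At 80.0 min, with 61 % of the flask's right-handed substrate left, the fork number leaves 24.9 % of the left-handed substrate, against 30 % found, and an excess of 31.6 %. The neighbour charged with 1.8 M of coupling partner keeps 25 % of its right-handed substrate at 80 min, so the same reckoning leaves 1.88 % of the left-handed substrate and an excess of 13.0 %. That neighbour gives 86.2 % product with excess 13.2 %.

All runs are calculated with made-up constants; noise was put on by code.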